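Locants C1–C9 and C1'–C6' are those of the target throughout: ring A is C1(=O)–C2=C3–C4(OAc)–C5H2–C6, ring B is C6–C7H2–C8(=O)–O–C9H, and the side chain on C9 is C1'H=C2'(CH3)–C3'H2–C4'H=C5'H–C6'(CH3)2OH.

## The problem

(+)-Miliusane XVII (26) is a 2-oxaspiro[4.5]decane in which a 4-acetoxycyclohex-2-enone (ring A) and a γ-butyrolactone (ring B) share the quaternary carbon C6, and C9 of ring B carries a (1E,4E)-dienyl chain ending in a tertiary alcohol. Three stereocentres have to be set: C4 (S), C6 (R) and C9 (R). C4 and C6 are 1,3-related through C5, with the C4 oxygen on the same face of ring A as C9, so one of them can control the other. C9 is exocyclic to ring A, with its alkenyl group on the C1 side of ring B, and needs a control element of its own. C6 is quaternary and cannot be corrected once formed. Several groups will not survive rough treatment: the γ-acetoxy enone (bases, nucleophiles), the allylic C9–O lactone bond, the skipped 1,4-diene with its doubly allylic C3' methylene, and the acid-labile tertiary allylic alcohol. The enabling feature is seen when ring A is written at the cyclohexa-2,5-diene level with C9 as a carboxyl group on C6: C6 is then prochiral and flanked by two enantiotopic alkenes, C1=C2 and C5=C4. Because C9 and the C4 oxygen are cis and 1,3-related, the C9 carboxylate can deliver the C4 oxygen itself, so that choosing one alkene fixes C6 and C4 together.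

## Retrosynthesis

**Enone, acetate and silyl groups (26 ⇒ 25 ⇒ 24 ⇒ 23).** No skeletal bond is cut. The C1 ketone is taken back to the allylic alcohol 25 because an enone would not survive the organometallic and alkoxide steps that build C9 and ring B. 25 comes from the bis-silyl ether 24, and the acetate is placed on the only free hydroxyl of 23. The forward steps are an acylation, a buffered desilylation and a mild oxidation, and each leaves the three stereocentres alone.

**Ring B, C8–O bond (23 ⇒ 22).** Cutting the lactone gives the diol tert-butyl ester 22. This cut is preferred to cutting C6–C7 or C7–C8, which would break the quaternary centre or require a carbonylation. The closure is unambiguous: the C4 oxygen is trans to the C7 arm and cannot reach C8, and the C1 oxygen is silylated, so only the C9 oxygen can lactonise.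

**C9–C1' bond (22 ⇒ 12 + 19).** This cut makes the route convergent and removes the whole side chain and the third stereocentre. C9 can receive its two substituents from a lactone carbonyl in either order: alkenyl then hydride (ketone reduction), or hydride then alkenyl (addition to lactol 12). The second order is chosen. In the magnesium-bridged open form of 12 the aldehyde oxygen is held over the C4 oxygen, and the open face of C9 is the one flanked by C5 and C7, away from ring A. Attack there places the alkenyl group on the C1 side of ring B, as in 26; hydride attack on the corresponding alkenyl ketone from the same face would give the C9 epimer. The forward step needs exo-face selectivity and tolerance of the tert-butyl ester.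

**Ring A oxygenation (12 ⇒ 11 ⇒ 10 ⇒ 7 ⇒ 6).** No carbon–carbon bond is cut. 12 is the half-reduced form of silyl ether 11, and the C1 oxygen with the C2=C3 alkene in 10 is traced to the C1=C2 alkene of 6 through epoxide 7. This transposition must precede the coupling, because the ring alkene is the least electron-rich of the three alkenes in the final skeleton and could not be epoxidised selectively afterwards. The forward sequence needs opening of the epoxide at C2, which the neopentyl character of C1 favours.

**C5–Br and the key C4–O bond (6 ⇒ 5 ⇒ 4).** Reductive removal of bromine leads back to bromolactone 5, and cutting its C4–O bond (with the C5–Br bond) gives the achiral dienyl acid 4. Cutting at C4–O rather than at a ring carbon–carbon bond removes all three stereocentres of 5 at once and leaves a meso-type precursor with a mirror plane. The forward reaction must pick one of two enantiotopic alkenes and close the lactone at C4 rather than at C5.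

**C6–C7 bond (4 ⇒ 1 + 2).** The quaternary carbon is formed by alkylating the Birch dianion of benzoic acid 1 with tert-butyl bromoacetate 2. No stereochemistry is involved, and the tert-butyl ester keeps the C8 carboxyl silent in the steps that follow.

**Side chain (19 ⇒ 18 ⇒ 16 ⇒ 15 ⇒ 13 + 14).** The (E)-2-methylalkenyl iodide 18 comes from methylalumination and iodination of the terminal alkyne of enynol 16. The (E)-C4'=C5' alkene of 16 comes from hydroxyl-directed reduction of skipped diyne 15. 15 is made by cutting the C3'–C4' bond into 2-methylbut-3-yn-2-ol 13 and propargyl bromide 14. Each alkene geometry is set by a stereospecific addition to an alkyne rather than by an olefination.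

## Roads not taken

**Alternative 1:** Four bonds (C1–C2, C1–C6, C7–C8, C8–O) are cut at once, leading to the acyclic (Z)-iodoalkene A2, which already carries C4, C9 and the full side chain. In the forward step Pd(PPh3)4, a zerovalent palladium complex, under carbon monoxide inserts into the vinyl iodide; CO insertion gives the C1 acylpalladium, 6-exo acylpalladation of the C6=C7 alkene creates the quaternary centre, and a second CO insertion at the neopentyl C7–Pd bond is captured by the C9 hydroxyl to give A1, two steps (desilylation, acetylation) from 26. Its merit is that both rings, the quaternary centre and two carbonyl carbons arise in one operation at the end of a convergent route; if the cascade behaved, it would be shorter and more convergent than the chosen plan. Its weak points are at C6: the quaternary centre forms under 1,3-induction from C4 or C9 in a cyclisation whose facial preference cannot be predicted. A2 needs two independent asymmetric steps and a (Z)-iodoalkene before the cascade, direct carbopalladation can compete with CO insertion, and the side-chain alkenes and the allylic C9–O bond are exposed to zerovalent palladium. The chosen plan has to set against the shorter cascade that its C6/C4 relationship is enforced by geometry and that its key substrate 4 is made in one step.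

**Alternative 2:** The C5–C6 bond is cut as a 1,2-shift, leading to the cyclopentenyl epoxy alcohol A4. BF3·OEt2 opens the epoxide at tertiary C6, and a ring carbon of the cyclopent-3-enol migrates anti to the departing oxygen, expanding the ring to the cyclohex-3-enone A3. The merit is stereospecificity: the epoxide configuration is transferred to C6 and C9 together, which controls C9 more rigorously than the addition in the chosen plan, and the symmetric cyclopentenol makes the choice of migrating carbon irrelevant. The weak points lie after the key step. A3 has no oxygen at C4 and its alkene is at C3=C4, so C4 would have to be oxidised with a remote stereochemical relationship to C6 and no built-in control. The side chain must be grown from a C1' alcohol through an epimerisable α-oxygenated aldehyde and a trisubstituted olefination, and the C7–C8 arm must still be oxidised. In step count and in control of C4 the chosen plan is clearly ahead; it concedes only the tighter C6/C9 relationship.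

**Alternative 3:** The C4–C5 and C1–C6 bonds are cut as a Diels–Alder reaction between the 1-silyloxy-4-acetoxydiene A7 and the 2-substituted acrolein A6 under a chiral cationic oxazaborolidine, giving A5. This road is better than the chosen plan in several respects: it is convergent, it sets three ring stereocentres in one catalytic step, and A5 already has the ring A pattern (C1–O, C2=C3, C4–OAc) with C9 as an aldehyde and C8 as an ester. The alkene transposition of the chosen route is not needed, and fewer steps would remain. Its weak points are the substrates and the selectivities. A6 is a β,γ-unsaturated ester that isomerises easily into conjugation and polymerises. A7 has donors at both termini, so regiochemistry rests only on the difference between silyloxy and acetoxy donation. The all-cis product requires the formyl group endo, whereas α-substituted acroleins often react formyl-exo under such catalysts. The acetate must then survive alkenylation at C9 under acyclic stereocontrol. Against the shorter sequence the chosen plan sets a stable substrate, no regiochemical question, a cis C4–O/C9 relationship that is structural, and a bicyclic scaffold that directs C9.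

Key step: step 2

Assumption: the route is written for the pseudoenantiomer of the step 2 catalyst that gives the (1R,5R,8R) lactone 5; nothing else depends on which one that is.

## Route

Step 1
Reactants: 1 benzoic acid; 2 tert-butyl bromoacetate
Product: 4 1-(2-tert-butoxy-2-oxoethyl)cyclohexa-2,5-diene-1-carboxylic acid, via dilithium enediolate 3 (not isolated)
Conditions: Li, NH3(l)/THF, −78 °C, to a persistent faint blue; then 2, −78 °C; NH4Cl; cold dilute HCl to pH 3
Reagents that add atoms: none
Why: Birch reduction–alkylation: lithium in ammonia reduces lithium benzoate to the cross-conjugated dianion 3, which is alkylated at the carboxyl-bearing carbon by the reactive α-bromo ester; 4 has a mirror plane through C6 and C3, so no stereocentre is formed.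

Step 2
Reactants: 4 1-(2-tert-butoxy-2-oxoethyl)cyclohexa-2,5-diene-1-carboxylic acid
Product: 5 tert-butyl 2-[(1R,5R,8R)-8-bromo-7-oxo-6-oxabicyclo[3.2.1]oct-2-en-1-yl]acetate
Conditions: N-bromosuccinimide, (DHQD)2PHAL or (DHQ)2PHAL [hydroquinidine or hydroquinine 1,4-phthalazinediyl diether] (10 mol%, the one that delivers the drawn configuration), CHCl3/hexane 1:1, −40 °C
Reagents that add atoms: N-bromosuccinimide, O=C1CCC(=O)N1Br
Why: Cinchona-alkaloid-catalysed desymmetrising bromolactonisation, the closest known type being the bis-cinchona phthalazine/N-bromosuccinimide bromolactonisation of 1-substituted cyclohexa-2,5-diene-1-carboxylic acids. The quinuclidine nitrogen ion-pairs with the carboxylic acid, and the catalyst-bound bromenium ion is delivered to one of the two enantiotopic alkenes on the ring face opposite the carboxylate. The carboxylate opens the bromiranium ion anti at C4 and closes the five-membered lactone in a 5-endo sense (C4–O formed, bromine left on C5), giving the 6-oxabicyclo[3.2.1]octene. A β-lactone from 4-exo attack at C5 is strained and can revert through the same bromiranium ion, so it should drain into the γ-lactone. C6 is set by the catalyst's choice of alkene; C4 follows because a two-atom bridge can only span C6 and C4 on one face; C5 follows from anti addition. The step needs enantiotopic-group selectivity, which rests on catalyst–carboxylate association at the prochiral centre, and chemoselectivity for the acid over the ester carbonyl, which the un-ionised tert-butyl ester secures.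

Step 3
Reactants: 5 tert-butyl 2-[(1R,5R,8R)-8-bromo-7-oxo-6-oxabicyclo[3.2.1]oct-2-en-1-yl]acetate
Product: 6 tert-butyl 2-[(1S,5R)-7-oxo-6-oxabicyclo[3.2.1]oct-2-en-1-yl]acetate
Conditions: Bu3SnH (1.5 equiv, 0.3 M), AIBN cat., benzene, 80 °C
Reagents that add atoms: none
Why: Radical chain dehalogenation: the secondary C5 radical is quenched by the stannane; β-scission of the C4–acyloxy bond is slow, and a high stannane concentration is meant to outrun homoallyl rearrangement. C6 and C4 are untouched.

Step 4
Reactants: 6 tert-butyl 2-[(1S,5R)-7-oxo-6-oxabicyclo[3.2.1]oct-2-en-1-yl]acetate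
Product: 7 tert-butyl 2-[(1S,2S,4R,6S)-8-oxo-3,7-dioxatricyclo[4.2.1.0(2,4)]nonan-1-yl]acetate (epoxide oxygen anti to the lactone bridge)
Conditions: mCPBA, NaHCO3, CH2Cl2, 0 → 23 °C
Reagents that add atoms: meta-chloroperoxybenzoic acid, OOC(=O)c1cccc(Cl)c1
Why: Prilezhaev epoxidation of the cis-disubstituted C1=C2 alkene from the face opposite the lactone bridge, which shields the other face at C2; lactone and ester are inert to the peracid.

Step 5
Reactants: 7 tert-butyl 2-[(1S,2S,4R,6S)-8-oxo-3,7-dioxatricyclo[4.2.1.0(2,4)]nonan-1-yl]acetate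
Product: 10 tert-butyl 2-[(1S,2R,5S)-2-hydroxy-7-oxo-6-oxabicyclo[3.2.1]oct-3-en-1-yl]acetate, via hydroxy selenide 8 (not isolated), via selenoxide 9 (not isolated)
Conditions: PhSeSePh, NaBH4, EtOH, 23 °C; then THF, 30% H2O2, pyridine, 0 → 23 °C
Reagents that add atoms: none
Why: Epoxide opening by benzeneselenolate and selenoxide syn-elimination: the soft nucleophile attacks C2 (C1 is neopentyl) in the trans-diaxial Fürst–Plattner mode, and the selenoxide eliminates toward C3, away from the carbinol carbon, which moves the alkene to C2=C3. The temporary C1 centre (oxygen anti to the bridge) comes from step 4 and is erased in step 16.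

Step 6
Reactants: 10 tert-butyl 2-[(1S,2R,5S)-2-hydroxy-7-oxo-6-oxabicyclo[3.2.1]oct-3-en-1-yl]acetate
Product: 11 tert-butyl 2-[(1S,2R,5S)-2-[(tert-butyldimethylsilyl)oxy]-7-oxo-6-oxabicyclo[3.2.1]oct-3-en-1-yl]acetate
Conditions: TBSOTf, 2,6-lutidine, CH2Cl2, −78 → 0 °C
Reagents that add atoms: tert-butyldimethylsilyl trifluoromethanesulfonate, CC(C)(C)[Si](C)(C)OS(=O)(=O)C(F)(F)F
Why: Silylation of the hindered C1 hydroxyl with a silyl triflate and a hindered base; low temperature and short contact keep the tert-butyl ester intact. The TBS group is chosen because it resists 1,3-migration in step 13.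

Step 7
Reactants: 11 tert-butyl 2-[(1S,2R,5S)-2-[(tert-butyldimethylsilyl)oxy]-7-oxo-6-oxabicyclo[3.2.1]oct-3-en-1-yl]acetate
Product: 12 tert-butyl 2-[(1S,2R,5S,7RS)-2-[(tert-butyldimethylsilyl)oxy]-7-hydroxy-6-oxabicyclo[3.2.1]oct-3-en-1-yl]acetate (both lactol anomers)
Conditions: i-Bu2AlH (1.1 equiv), CH2Cl2, −78 °C; Rochelle salt work-up
Reagents that add atoms: none
Why: Partial reduction of a lactone: the aluminium hemiacetal of the strained bridged lactone persists at −78 °C and gives the lactol on work-up, while the hindered tert-butyl ester is not reduced at this temperature.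

Step 8
Reactants: 13 2-methylbut-3-yn-2-ol; 14 propargyl bromide
Product: 15 2-methylhepta-3,6-diyn-2-ol
Conditions: CuI, NaI, K2CO3, DMF, 23 °C, 13 in threefold excess
Reagents that add atoms: none
Why: Copper-mediated alkynyl–propargyl coupling: the copper acetylide of 13 displaces the halide of 14 to give the skipped diyne; the excess of 13 suppresses a second propargylation of the product.

Step 9
Reactants: 15 2-methylhepta-3,6-diyn-2-ol
Product: 16 (E)-2-methylhept-3-en-6-yn-2-ol
Conditions: NaAlH2(OCH2CH2OCH3)2, THF, 0 → 23 °C; aqueous Rochelle salt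
Reagents that add atoms: none
Why: Hydroxyl-directed trans-hydroalumination of a propargylic alcohol: the aluminium alkoxide delivers hydride only to the internal alkyne, and protonolysis gives the (E)-alkene; the isolated terminal alkyne is not reduced.

Step 10
Reactants: 16 (E)-2-methylhept-3-en-6-yn-2-ol
Product: 18 (3E,6E)-7-iodo-2,6-dimethylhepta-3,6-dien-2-ol, via alkenylalane 17 (not isolated)
Conditions: Me3Al (3.5 equiv), Cp2ZrCl2 (0.3 equiv), CH2Cl2, 0 → 23 °C; then I2, THF, −30 → 0 °C
Reagents that add atoms: trimethylaluminium, C[Al](C)C; iodine, II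
Why: Zirconium-catalysed carboalumination (Negishi) of the terminal alkyne: syn addition puts methyl on the internal carbon and aluminium on the terminus, and iododealumination with retention gives the (E)-2-methylalkenyl iodide; the hydroxyl is carried as its aluminium alkoxide.

Step 11
Reactants: 18 (3E,6E)-7-iodo-2,6-dimethylhepta-3,6-dien-2-ol
Product: 19 triethyl{[(3E,6E)-7-iodo-2,6-dimethylhepta-3,6-dien-2-yl]oxy}silane
Conditions: TESOTf, 2,6-lutidine, CH2Cl2, −78 °C
Reagents that add atoms: triethylsilyl trifluoromethanesulfonate, CC[Si](CC)(CC)OS(=O)(=O)C(F)(F)F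
Why: Silylation of the tertiary allylic alcohol under non-ionising conditions, so that no acidic proton interferes with the lithium–iodine exchange.

Step 12
Reactants: 19 triethyl{[(3E,6E)-7-iodo-2,6-dimethylhepta-3,6-dien-2-yl]oxy}silane; 12 tert-butyl 2-[(1S,2R,5S,7RS)-2-[(tert-butyldimethylsilyl)oxy]-7-hydroxy-6-oxabicyclo[3.2.1]oct-3-en-1-yl]acetate
Product: 22 tert-butyl 2-[(1R,2R,5S)-2-[(tert-butyldimethylsilyl)oxy]-5-hydroxy-1-[(1R,2E,5E)-1-hydroxy-3,7-dimethyl-7-[(triethylsilyl)oxy]octa-2,5-dien-1-yl]cyclohex-3-en-1-yl]acetate, via alkenyllithium 20 (not isolated), via alkenylmagnesium bromide 21 (not isolated)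
Conditions: 19 (2.5 equiv), t-BuLi (5 equiv), Et2O, −78 °C; MgBr2·OEt2, −78 → −20 °C; then 12, −78 → 0 °C; aqueous NH4Cl
Reagents that add atoms: none
Why: Lithium–iodine exchange with retention, transmetalation to magnesium and chelation-controlled addition to a lactol: the first equivalent of 21 deprotonates 12 and opens it to a C4 magnesium alkoxide that stays bridged to the C9 aldehyde oxygen in the shape of the former lactone. The second equivalent attacks C9 from the open face flanked by C5 and C7, away from ring A, which gives the (R)-carbinol; the tert-butyl ester is too hindered to react below 0 °C.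

Step 13
Reactants: 22 tert-butyl 2-[(1R,2R,5S)-2-[(tert-butyldimethylsilyl)oxy]-5-hydroxy-1-[(1R,2E,5E)-1-hydroxy-3,7-dimethyl-7-[(triethylsilyl)oxy]octa-2,5-dien-1-yl]cyclohex-3-en-1-yl]acetate
Product: 23 (1R,5R,6R,9S)-6-[(tert-butyldimethylsilyl)oxy]-1-[(1E,4E)-2,6-dimethyl-6-[(triethylsilyl)oxy]hepta-1,4-dien-1-yl]-9-hydroxy-2-oxaspiro[4.5]dec-7-en-3-one
Conditions: NaH (2.2 equiv), THF, 0 → 23 °C; aqueous NH4Cl
Reagents that add atoms: none
Why: Alkoxide-mediated intramolecular transesterification: the C9 alkoxide attacks C8 in a 5-exo-trig closure and expels tert-butoxide. The C4 alkoxide is trans to the C7 arm and cannot reach C8, and the C1 oxygen is silylated, so only the spiro lactone can form.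

Step 14
Reactants: 23 (1R,5R,6R,9S)-6-[(tert-butyldimethylsilyl)oxy]-1-[(1E,4E)-2,6-dimethyl-6-[(triethylsilyl)oxy]hepta-1,4-dien-1-yl]-9-hydroxy-2-oxaspiro[4.5]dec-7-en-3-one
Product: 24 (1R,5R,7S,10R)-10-[(tert-butyldimethylsilyl)oxy]-1-[(1E,4E)-2,6-dimethyl-6-[(triethylsilyl)oxy]hepta-1,4-dien-1-yl]-3-oxo-2-oxaspiro[4.5]dec-8-en-7-yl acetate
Conditions: Ac2O, pyridine, DMAP cat., CH2Cl2, 0 → 23 °C
Reagents that add atoms: acetic anhydride, CC(=O)OC(C)=O
Why: DMAP-catalysed acetylation of the only free hydroxyl, the secondary allylic C4–OH; the C4–O bond is not broken, so the configuration is retained.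

Step 15
Reactants: 24 (1R,5R,7S,10R)-10-[(tert-butyldimethylsilyl)oxy]-1-[(1E,4E)-2,6-dimethyl-6-[(triethylsilyl)oxy]hepta-1,4-dien-1-yl]-3-oxo-2-oxaspiro[4.5]dec-8-en-7-yl acetate
Product: 25 (1R,5S,7S,10R)-10-hydroxy-1-[(1E,4E)-6-hydroxy-2,6-dimethylhepta-1,4-dien-1-yl]-3-oxo-2-oxaspiro[4.5]dec-8-en-7-yl acetate
Conditions: HF·pyridine, pyridine, THF, 0 → 23 °C
Reagents that add atoms: none
Why: Fluoride desilylation under buffered, weakly acidic conditions removes the tertiary TES and the secondary TBS ether without ionising the tertiary allylic alcohol or cleaving the acetate. Basic fluoride is avoided because a C1 alkoxide, which is cis to the C7 arm, could translactonise onto C8.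

Step 16
Reactants: 25 (1R,5S,7S,10R)-10-hydroxy-1-[(1E,4E)-6-hydroxy-2,6-dimethylhepta-1,4-dien-1-yl]-3-oxo-2-oxaspiro[4.5]dec-8-en-7-yl acetate
Product: 26 (+)-miliusane XVII, (1R,5R,7S)-1-[(1E,4E)-6-hydroxy-2,6-dimethylhepta-1,4-dien-1-yl]-3,10-dioxo-2-oxaspiro[4.5]dec-8-en-7-yl acetate
Conditions: Dess–Martin periodinane, NaHCO3, CH2Cl2, 0 → 23 °C
Reagents that add atoms: none
Why: Dess–Martin oxidation of the secondary allylic C1 alcohol to the enone under bicarbonate buffer; the tertiary alcohol cannot be oxidised, and C6 is quaternary, so C4, C6 and C9 cannot epimerise.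

## Compound list

1 | benzoic acid | OC(=O)c1ccccc1 | starting material
2 | tert-butyl bromoacetate | CC(C)(C)OC(=O)CBr | starting material
3 | dilithium enediolate of 1,4-dihydrobenzoic acid (Birch dianion) | [Li+].[Li+].[O-]C([O-])=C1C=CCC=C1 | intermediate
4 | 1-(2-tert-butoxy-2-oxoethyl)cyclohexa-2,5-diene-1-carboxylic acid | CC(C)(C)OC(=O)CC1(C=CCC=C1)C(=O)O | intermediate
5 | tert-butyl 2-[(1R,5R,8R)-8-bromo-7-oxo-6-oxabicyclo[3.2.1]oct-2-en-1-yl]acetate | CC(C)(C)OC(=O)C[C@@]12C=CC[C@@H](OC1=O)[C@@H]2Br | intermediate
6 | tert-butyl 2-[(1S,5R)-7-oxo-6-oxabicyclo[3.2.1]oct-2-en-1-yl]acetate | CC(C)(C)OC(=O)C[C@@]12C=CC[C@@H](OC1=O)C2 | intermediate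
7 | tert-butyl 2-[(1S,2S,4R,6S)-8-oxo-3,7-dioxatricyclo[4.2.1.0(2,4)]nonan-1-yl]acetate | CC(C)(C)OC(=O)C[C@@]12[C@@H]3O[C@@H]3C[C@@H](OC1=O)C2 | intermediate
8 | tert-butyl 2-[(1S,2S,3S,5S)-2-hydroxy-7-oxo-3-(phenylselanyl)-6-oxabicyclo[3.2.1]octan-1-yl]acetate | CC(C)(C)OC(=O)C[C@@]12[C@H](O)[C@@H]([Se]c3ccccc3)C[C@@H](OC1=O)C2 | intermediate
9 | tert-butyl 2-[(1S,2S,3S,5S)-2-hydroxy-7-oxo-3-(phenylseleninyl)-6-oxabicyclo[3.2.1]octan-1-yl]acetate (both configurations at selenium) | CC(C)(C)OC(=O)C[C@@]12[C@H](O)[C@@H]([Se](=O)c3ccccc3)C[C@@H](OC1=O)C2 | intermediate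
10 | tert-butyl 2-[(1S,2R,5S)-2-hydroxy-7-oxo-6-oxabicyclo[3.2.1]oct-3-en-1-yl]acetate | CC(C)(C)OC(=O)C[C@@]12[C@H](O)C=C[C@@H](OC1=O)C2 | intermediate
11 | tert-butyl 2-[(1S,2R,5S)-2-[(tert-butyldimethylsilyl)oxy]-7-oxo-6-oxabicyclo[3.2.1]oct-3-en-1-yl]acetate | CC(C)(C)OC(=O)C[C@@]12[C@H](O[Si](C)(C)C(C)(C)C)C=C[C@@H](OC1=O)C2 | intermediate
12 | tert-butyl 2-[(1S,2R,5S,7RS)-2-[(tert-butyldimethylsilyl)oxy]-7-hydroxy-6-oxabicyclo[3.2.1]oct-3-en-1-yl]acetate | CC(C)(C)OC(=O)C[C@@]12[C@H](O[Si](C)(C)C(C)(C)C)C=C[C@@H](OC1O)C2 | intermediate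
13 | 2-methylbut-3-yn-2-ol | CC(C)(O)C#C | starting material
14 | propargyl bromide (3-bromoprop-1-yne) | C#CCBr | starting material
15 | 2-methylhepta-3,6-diyn-2-ol | CC(C)(O)C#CCC#C | intermediate
16 | (E)-2-methylhept-3-en-6-yn-2-ol | CC(C)(O)/C=C/CC#C | intermediate
17 | [(1E,4E)-6-(dimethylalumanyloxy)-2,6-dimethylhepta-1,4-dien-1-yl]dimethylalumane | C[Al](C)/C=C(\C)C/C=C/C(C)(C)O[Al](C)C | intermediate
18 | (3E,6E)-7-iodo-2,6-dimethylhepta-3,6-dien-2-ol | I/C=C(\C)C/C=C/C(C)(C)O | intermediate
19 | triethyl{[(3E,6E)-7-iodo-2,6-dimethylhepta-3,6-dien-2-yl]oxy}silane | I/C=C(\C)C/C=C/C(C)(C)O[Si](CC)(CC)CC | intermediate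
20 | [(1E,4E)-2,6-dimethyl-6-[(triethylsilyl)oxy]hepta-1,4-dien-1-yl]lithium | [Li]/C=C(\C)C/C=C/C(C)(C)O[Si](CC)(CC)CC | intermediate
21 | [(1E,4E)-2,6-dimethyl-6-[(triethylsilyl)oxy]hepta-1,4-dien-1-yl]magnesium bromide | Br[Mg]/C=C(\C)C/C=C/C(C)(C)O[Si](CC)(CC)CC | intermediate
22 | tert-butyl 2-[(1R,2R,5S)-2-[(tert-butyldimethylsilyl)oxy]-5-hydroxy-1-[(1R,2E,5E)-1-hydroxy-3,7-dimethyl-7-[(triethylsilyl)oxy]octa-2,5-dien-1-yl]cyclohex-3-en-1-yl]acetate | CC(C)(C)OC(=O)C[C@@]1([C@H](O)/C=C(\C)C/C=C/C(C)(C)O[Si](CC)(CC)CC)C[C@H](O)C=C[C@H]1O[Si](C)(C)C(C)(C)C | intermediate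
23 | (1R,5R,6R,9S)-6-[(tert-butyldimethylsilyl)oxy]-1-[(1E,4E)-2,6-dimethyl-6-[(triethylsilyl)oxy]hepta-1,4-dien-1-yl]-9-hydroxy-2-oxaspiro[4.5]dec-7-en-3-one | O[C@@H]1C=C[C@@H](O[Si](C)(C)C(C)(C)C)[C@@]2(CC(=O)O[C@@H]2/C=C(\C)C/C=C/C(C)(C)O[Si](CC)(CC)CC)C1 | intermediate
24 | (1R,5R,7S,10R)-10-[(tert-butyldimethylsilyl)oxy]-1-[(1E,4E)-2,6-dimethyl-6-[(triethylsilyl)oxy]hepta-1,4-dien-1-yl]-3-oxo-2-oxaspiro[4.5]dec-8-en-7-yl acetate | CC(=O)O[C@@H]1C=C[C@@H](O[Si](C)(C)C(C)(C)C)[C@@]2(CC(=O)O[C@@H]2/C=C(\C)C/C=C/C(C)(C)O[Si](CC)(CC)CC)C1 | intermediate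
25 | (1R,5S,7S,10R)-10-hydroxy-1-[(1E,4E)-6-hydroxy-2,6-dimethylhepta-1,4-dien-1-yl]-3-oxo-2-oxaspiro[4.5]dec-8-en-7-yl acetate | CC(=O)O[C@@H]1C=C[C@@H](O)[C@@]2(CC(=O)O[C@@H]2/C=C(\C)C/C=C/C(C)(C)O)C1 | intermediate
26 | (+)-miliusane XVII, (1R,5R,7S)-1-[(1E,4E)-6-hydroxy-2,6-dimethylhepta-1,4-dien-1-yl]-3,10-dioxo-2-oxaspiro[4.5]dec-8-en-7-yl acetate | CC(=O)O[C@@H]1C=CC(=O)[C@@]2(CC(=O)O[C@@H]2/C=C(\C)C/C=C/C(C)(C)O)C1 | target

## Step count and uncertain steps

Total: 16 steps. Longest linear sequence: 12 steps from benzoic acid (steps 1–7 and 12–16); the side chain takes 4 steps (8–11).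

**Step 2 (key step).** The catalyst may discriminate poorly between the enantiotopic alkenes, because the prochiral centre carries two carbonyl-bearing arms of similar size. The kinetic β-lactone may also be trapped instead of reverting, and the ester carbonyl may take part in a 5-exo closure with loss of isobutene. Fallback by auxiliary control, setting out from 1: benzoic acid is converted into its chloride and then into the C2-symmetric amide [trans-2,5-bis(methoxymethyl)pyrrolidin-1-yl](phenyl)methanone F1 (whichever enantiomer directs correctly). Birch reduction–alkylation of this tertiary benzamide (K, NH3, one equivalent of t-BuOH, then 2) would give tert-butyl 2-{1-[trans-2,5-bis(methoxymethyl)pyrrolidine-1-carbonyl]cyclohexa-2,5-dien-1-yl}acetate F2, in which the two alkenes are diastereotopic. N-Bromosuccinimide in aqueous THF would then close the amide oxygen onto C4, and hydrolysis of the iminium ether would release the auxiliary and return the route to 5.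

**Step 3.** The C5 radical is homoallylic to C1=C2 and may undergo a 1,2-vinyl shift through a cyclopropylcarbinyl radical (ring contraction), or lose the C4 carboxylate by β-scission and regenerate a dienyl acid.

**Step 5.** The selenolate must approach C2 beneath the lactone bridge, so the opening may be slow or misdirected. Ethanolysis of the strained lactone may compete, and the C1 alkoxide, which is cis to the C7 arm, may attack the tert-butyl ester. Fallback by an ene reaction, setting out from 6: singlet oxygen (O2, tetraphenylporphyrin, visible light, CH2Cl2) can add only at C1 with abstraction of a C3 hydrogen, because C6 has none. Attack from the exo face would give tert-butyl 2-[(1S,2R,5S)-2-hydroperoxy-7-oxo-6-oxabicyclo[3.2.1]oct-3-en-1-yl]acetate F3 (Schenck ene reaction), and reduction with triphenylphosphine would return the route to 10.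

**Step 12.** Facial selectivity at C9 may be poor if the magnesium bridge between the C4 alkoxide and the aldehyde is not maintained, for example after a ring flip that places C9 equatorial; the lactol may also open incompletely. Fallback by reversing the order with reagent control, setting out from 11: addition of alkenyllithium 20 to the lactone carbonyl at −78 °C would give the hydroxy enone tert-butyl 2-[(1S,2R,5S)-2-[(tert-butyldimethylsilyl)oxy]-1-[(2E,5E)-3,7-dimethyl-7-[(triethylsilyl)oxy]octa-2,5-dienoyl]-5-hydroxycyclohex-3-en-1-yl]acetate F4. Corey–Bakshi–Shibata reduction ((S)-2-methyl-CBS-oxazaborolidine, catecholborane, the quaternary carbon acting as the large group) would then return the route to 22.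

**Step 13.** Under alkoxide conditions the silyl group may migrate from the C1 oxygen to the C9 oxygen, after which the wrong oxygen would close onto C8; expulsion of tert-butoxide may also be sluggish. Fallback by acyl activation instead of alkoxide attack, setting out from 22: TMSOTf/2,6-lutidine would convert the tert-butyl ester into a silyl ester (the hydroxyls being silylated transiently), and mild methanolysis with citric acid would give 2-[(1R,2R,5S)-2-[(tert-butyldimethylsilyl)oxy]-5-hydroxy-1-[(1R,2E,5E)-1-hydroxy-3,7-dimethyl-7-[(triethylsilyl)oxy]octa-2,5-dien-1-yl]cyclohex-3-en-1-yl]acetic acid F5. Carbodiimide lactonisation (EDC·HCl, DMAP) would return the route to 23.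

## Further compounds

F1 | step 2 | [trans-2,5-bis(methoxymethyl)pyrrolidin-1-yl](phenyl)methanone (one enantiomer; auxiliary drawn without its configuration here and in F2) | O=C(c1ccccc1)N1C(COC)CCC1COC
F2 | step 2 | tert-butyl 2-{1-[trans-2,5-bis(methoxymethyl)pyrrolidine-1-carbonyl]cyclohexa-2,5-dien-1-yl}acetate | CC(C)(C)OC(=O)CC1(C=CCC=C1)C(=O)N1C(COC)CCC1COC
F3 | step 5 | tert-butyl 2-[(1S,2R,5S)-2-hydroperoxy-7-oxo-6-oxabicyclo[3.2.1]oct-3-en-1-yl]acetate | CC(C)(C)OC(=O)C[C@@]12[C@H](OO)C=C[C@@H](OC1=O)C2
F4 | step 12 | tert-butyl 2-[(1S,2R,5S)-2-[(tert-butyldimethylsilyl)oxy]-1-[(2E,5E)-3,7-dimethyl-7-[(triethylsilyl)oxy]octa-2,5-dienoyl]-5-hydroxycyclohex-3-en-1-yl]acetate | CC(C)(C)OC(=O)C[C@@]1(C(=O)/C=C(\C)C/C=C/C(C)(C)O[Si](CC)(CC)CC)C[C@H](O)C=C[C@H]1O[Si](C)(C)C(C)(C)C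
F5 | step 13 | 2-[(1R,2R,5S)-2-[(tert-butyldimethylsilyl)oxy]-5-hydroxy-1-[(1R,2E,5E)-1-hydroxy-3,7-dimethyl-7-[(triethylsilyl)oxy]octa-2,5-dien-1-yl]cyclohex-3-en-1-yl]acetic acid | OC(=O)C[C@@]1([C@H](O)/C=C(\C)C/C=C/C(C)(C)O[Si](CC)(CC)CC)C[C@H](O)C=C[C@H]1O[Si](C)(C)C(C)(C)C
A1 | alternative 1 | (1R,5R,9S)-9-[(tert-butyldimethylsilyl)oxy]-1-[(1E,4E)-6-hydroxy-2,6-dimethylhepta-1,4-dien-1-yl]-2-oxaspiro[4.5]dec-7-ene-3,6-dione | CC(C)(C)[Si](C)(C)O[C@@H]1C=CC(=O)[C@@]2(CC(=O)O[C@@H]2/C=C(\C)C/C=C/C(C)(C)O)C1
A2 | alternative 1 | (1Z,3S,6R,7E,10E)-3-[(tert-butyldimethylsilyl)oxy]-1-iodo-8,12-dimethyl-5-methylidenetrideca-1,7,10-triene-6,12-diol | I/C=C\[C@@H](O[Si](C)(C)C(C)(C)C)CC(=C)[C@H](O)/C=C(\C)C/C=C/C(C)(C)O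
A3 | alternative 2 | 2-[2-[(tert-butyldimethylsilyl)oxy]-1-hydroxyethyl]-2-[2-[(4-methoxybenzyl)oxy]ethyl]cyclohex-4-en-1-one | O=C1CC=CC[C@@]1(CCOCc2ccc(OC)cc2)[C@H](O)CO[Si](C)(C)C(C)(C)C
A4 | alternative 2 | 1-[(2R,3R)-3-{[(tert-butyldimethylsilyl)oxy]methyl}-2-{2-[(4-methoxybenzyl)oxy]ethyl}oxiran-2-yl]cyclopent-3-en-1-ol | OC1(CC=CC1)[C@]2(CCOCc3ccc(OC)cc3)O[C@@H]2CO[Si](C)(C)C(C)(C)C
A5 | alternative 3 | methyl 2-[5-acetoxy-2-[(tert-butyldimethylsilyl)oxy]-1-formylcyclohex-3-en-1-yl]acetate, formyl, silyloxy and acetoxy groups all cis | CC(=O)O[C@@H]1C=C[C@H](O[Si](C)(C)C(C)(C)C)[C@@](C=O)(CC(=O)OC)C1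
A6 | alternative 3 | methyl 3-formylbut-3-enoate | COC(=O)CC(=C)C=O
A7 | alternative 3 | (1E,3E)-4-[(tert-butyldimethylsilyl)oxy]buta-1,3-dien-1-yl acetate | CC(=O)O/C=C/C=C/O[Si](C)(C)C(C)(C)C
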